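**Remarks on conventions and assumptions**

- Germacrane locants are used for all ring compounds: C1–C10 is the carbocycle, C14 the methyl on C10, C15 the methyl on C4, C12 the lactone carbonyl (bonded to C11 and to the oxygen on C8), C13 the methyl on C11.
- "Upper face" means the face of the six- or ten-membered ring that carries H7 and the lactone oxygen on C8. "Lower face" is the face of H8 and of C11 with its oxygen substituent.
- 1-Methylcyclobutene (16) is taken as a purchasable speciality alkene; otherwise it is one base-isomerisation step from methylenecyclobutane.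
- The angeloyl donor 23 is made once as a filtered toluene solution and serves both esterifications.

## Analysis of the target

Target 27 is a germacranolide: a ten-membered carbocycle (C1–C10) trans-fused at C7–C8 to a γ-lactone, with a Z trisubstituted C1=C10 alkene, a C4–C5 epoxide and two (Z)-2-methylbut-2-enoates, one on the secondary O6 and one on the tertiary O11. It has six stereocentres (4S,5S,6S,7S,8R,11R): H7 and H8 are trans, the C11 oxygen lies on the same lactone face as C6, and the epoxide is trans, so it derives from a 4E alkene. In a flat drawing O6, the epoxide oxygen at C5 and C11 lie on the lower face, and H5, H6 and H7 on the upper face. The sensitive groups are the angelates, which isomerise to tiglates under nucleophilic catalysis, base, light or heat, and the epoxide, which can cyclise across the ring under acid. Until C6 is reduced, H7 is α to a ketone and the lactone oxygen sits β to that ketone, so epimerisation and β-elimination threaten. The hard part is a medium ring that needs a Z alkene at C1=C10 and an E alkene at C4=C5 at once, followed by stereocontrol at C4, C5 and C6 and a hindered tertiary angelate. The strategy rests on one feature: with the epoxide read as an alkene, C1, C10, C4 and C5 are the four sp2 carbons of a 1,5-diene, and they can be tied back as a cyclobutane C1–C4–C5–C10 that shares C1–C4 with a second cyclobutane (C1–C2–C3–C4) and C5–C10 with a six-membered ketone ring (C5–C6–C7–C8–C9–C10), as in 17. The trans-fused lactone on C7–C8 of that six-membered ring locks its chair, and this lock turns the relative configuration of 17 into the alkene geometry of the ten-membered ring.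

## Retrosynthetic reasoning

**Esters (27 ⇒ 25 ⇒ 24 ⇒ 21; acyl donor 23 ⇒ 22).** Both O-acyl bonds are cut first. An angelate would not survive the light and heat used to build the ring, and the secondary and the tertiary hydroxyl need different acylation conditions. Both esters come from the same mixed anhydride 23, made from 22 in a separate operation without a nucleophilic catalyst. The C6 ester goes on thermally while O11 is still silylated (21 → 24). The silyl group is then removed (25) and the tertiary alkoxide is acylated last (27).

**Epoxide and C6 carbinol (21 ⇒ 20 ⇒ 19).** The C4–O and C5–O bonds are cut back to the 4E alkene of 20, and the C6–H bond back to the ketone of 19. This leaves a cross-ring dienone whose only stereocentres are C7, C8 and C11. Forward, a 1,2-reduction sets C6 from the outer face of the ring, and the new hydroxyl then delivers oxygen to C4=C5. This makes the epoxidation chemoselective against C1=C10 and fixes its face.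

**Ten-membered ring (19 ⇒ 17, the key disconnection).** The C1–C4 and C5–C10 bonds are re-formed, which folds the ring into the tricyclic ketone 17. No cyclisation of an open chain is needed, because the medium ring is released from small-ring strain. Forward, the step has to break exactly these two bonds, must not continue by Cope rearrangement, and has to give 1(10)Z and 4E. The geometry is decided by which of C9 and C6 is axial on the intermediate diyl chair. That in turn is fixed by the lactone-locked cyclohexanone chair and by the face of the six-membered ring that carries the cyclobutane in 17.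

**Cyclobutane (17 ⇒ 15 + 16).** The C10–C1 and C5–C4 bonds are cut, giving the 3-methylcyclohexenone 15 and the cyclobutene 16. Forward this is an enone–alkene [2+2] photocycloaddition. It must be head-to-head (C4 on C5, C1 on C10), cis-anti-cis, and on the upper face of 15. The C11 silyl ether on the lower face is the steering group for the face.

**Lactone and C11 (15 ⇒ 14 ⇒ 12 ⇒ 9 + 10).** The silyl group is removed and the lactone C12–O8 bond opened. The C7–C11 bond is then cut as an aldol between the α′-enolate of the silyloxy enone 9 and the ketone carbonyl of 10. This is the shortest way to bring in C11, C12 and C13 together with the tertiary oxygen. Forward, the aldol sets C7 (anti to the C8 silyloxy group) and C11 (closed, chelated transition state), and lactonisation ties both to C8.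

**Cyclohexenone (9 ⇒ 8 ⇒ 6 + 7; 6 ⇒ 5 ⇒ 4 ⇒ 2 + 3; 2 ⇒ 1).** The C5=C10 bond of 9 is cut by ring-closing metathesis to dienone 8, which keeps the two ends of the chain distinct and so keeps C8 stereogenic. The vinyl ketone comes from Weinreb amide 6 and 7. The C9–C10 bond comes from opening epoxide 2 with 3. C8, the only stereocentre that is bought, comes from the chiral-pool chlorohydrin 1. All other stereocentres are relayed from it.

## Alternatives that were turned down

**Alternative 1: citramalate core, lactone closed by dynamic-kinetic ketone reduction.** The disconnection is the lactone C8–O bond together with the C7 and C8 stereocentres. It leads to the acyclic β-keto thioester A1, in which C11 with its hydroxyl, methyl and C12 comes from citramalate, C6 is a thioester and C1 is a Z vinyl iodide. Forward, RuCl(p-cymene)(TsDPEN) in HCO2H/Et3N would reduce the C8 ketone while C7 epimerises, and the C8 alkoxide would close the lactone to A2.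

- For it: C11 comes from the chiral pool, the Z geometry is fixed in a small fragment, and one catalytic step sets C7 and C8 and closes the lactone. On the security of C11 and of the Z alkene it is stronger than the chosen route, which relies on an aldol transition state and on a conformational lock.
- Against it: A2 holds only C1 and C6–C13. Two more C–C bonds (C1–C2 and C5–C6) and the medium-ring closure are still to be made, and the strategy offers nothing for them. The reduction must select one of four diastereomers next to a quaternary carbinol whose own configuration may be mismatched with the catalyst. A vinyl iodide and a thioester are exposed to the hydride RuH(p-cymene)(TsDPEN).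
- Compared: the chosen strategy makes the ring in one unimolecular step from a six-membered ring, so after its key step only functional-group work remains.

**Alternative 2: samarium pinacol ring closure, epoxide by single inversion.** The disconnection is C4–C5, giving the keto aldehyde A3. SmI2 would couple the C5 aldehyde with the C4 methyl ketone to the ten-membered cis-diol A4. Sulfonylation of the C5 hydroxyl and displacement by O4 would then give the epoxide with inversion at C5.

- For it: the ring closes at the bond that carries both epoxide oxygens, so neither an E alkene nor a directed epoxidation is needed, and the Z alkene is preset. On the chemoselectivity of the oxidation it is as strong as or stronger than the chosen route.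
- Against it: the coupling must give one of four diol diastereomers relative to C6, controlled only by the conformation of a flexible chain. Divalent samarium cleaves α-oxygenated carbonyl compounds, so the C11 silyloxy group next to the lactone carbonyl and the C6 ether next to the aldehyde are at risk. High dilution is needed. A3 must carry C6, C7, C8, C11 and the Z alkene in an open chain, which makes the route long.
- Compared: the chosen strategy replaces a medium-ring closure under dilution by a strain-driven ring opening.

**Alternative 3: B-alkyl Suzuki macrocyclisation at the C1–C2 bond.** The disconnection is C1–C2, giving the iodo diene A5. 9-BBN would hydroborate its terminal vinyl group, and Pd(dppf)Cl2 with AsPh3 and Cs2CO3 would couple the C2 alkylborane with the Z C1 iodide to A6, which is the silyl ether of 20.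

- For it: both alkene geometries are fixed before the ring is closed, and C6 is already set. This is clearly stronger than the chosen strategy, in which the geometries depend on the face taken by the photocycloaddition. The conditions are mild and the product joins the same endgame.
- Against it: 9-BBN has to discriminate the terminal alkene of a 1,3-diene, with allylborane formation as a side path. Reductive elimination must build a ten-membered ring holding two trisubstituted alkenes, the most strained ring size for such closures, so protodeboronation and β-hydride elimination can compete. High dilution is needed. A5, with four stereocentres, an E diene and a Z iodide, needs a long linear synthesis.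
- Compared: the chosen strategy gives the same ring in two steps from a bicyclic enone without dilution, at the price of a conformational rather than a built-in geometry control.

Key step: step 11

## Route

**Step 1**
Reactants: 1 ethyl (3S)-4-chloro-3-hydroxybutanoate
Product: 2 ethyl 2-[(2S)-oxiran-2-yl]acetate
Conditions: Ag2O (1.2 equiv), MeCN, 60 °C
Reagents that add atoms: none
Why: Silver-assisted intramolecular Williamson etherification of a chlorohydrin; the neutral medium avoids the base-induced β-elimination of the β,γ-epoxy ester, and the stereocentre is not touched.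

**Step 2**
Reactants: 2 ethyl 2-[(2S)-oxiran-2-yl]acetate; 3 isopropenylmagnesium bromide
Product: 4 ethyl (3R)-3-hydroxy-5-methylhex-5-enoate
Conditions: 3 (1.5 equiv), CuI (10 mol%), THF, −40 °C; aq. NH4Cl
Reagents that add atoms: none
Why: Copper-catalysed Grignard opening of a terminal epoxide at its CH2 carbon (SN2); the ester survives at this temperature and the carbinol centre (the later C8) is untouched.

**Step 3**
Reactants: 4 ethyl (3R)-3-hydroxy-5-methylhex-5-enoate
Product: 5 ethyl (3R)-3-[(tert-butyldimethylsilyl)oxy]-5-methylhex-5-enoate
Conditions: TBSCl, imidazole, DMF, rt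
Reagents that add atoms: tert-butyldimethylsilyl chloride, CC(C)(C)[Si](C)(C)Cl
Why: Standard silylation of a secondary alcohol; the ether blocks β-elimination and directs the later aldol.

**Step 4**
Reactants: 5 ethyl (3R)-3-[(tert-butyldimethylsilyl)oxy]-5-methylhex-5-enoate
Product: 6 (3R)-3-[(tert-butyldimethylsilyl)oxy]-N-methoxy-N,5-dimethylhex-5-enamide
Conditions: MeNH(OMe)·HCl, i-PrMgCl, THF, −20 °C
Reagents that add atoms: N,O-dimethylhydroxylamine hydrochloride, CNOC.Cl
Why: Aminolysis of an ester by a magnesium amide to the Weinreb amide, a routine conversion that a β-silyloxy group tolerates.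

**Step 5**
Reactants: 6 (3R)-3-[(tert-butyldimethylsilyl)oxy]-N-methoxy-N,5-dimethylhex-5-enamide; 7 vinylmagnesium bromide
Product: 8 (5R)-5-[(tert-butyldimethylsilyl)oxy]-7-methylocta-1,7-dien-3-one
Conditions: 7 (1.5 equiv), THF, −78 → 0 °C; inverse quench into cold aq. HCl
Reagents that add atoms: none
Why: Weinreb ketone synthesis; the chelated tetrahedral intermediate stops over-addition, and the cold acidic quench keeps the liberated amine from adding to the vinyl ketone.

**Step 6**
Reactants: 8 (5R)-5-[(tert-butyldimethylsilyl)oxy]-7-methylocta-1,7-dien-3-one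
Product: 9 (5R)-5-[(tert-butyldimethylsilyl)oxy]-3-methylcyclohex-2-en-1-one
Conditions: RuCl2(=CHPh)(PCy3)(H2IMes) (second-generation Grubbs catalyst, 3 mol%), CH2Cl2 (0.01 M), 40 °C
Reagents that add atoms: none
Why: Ring-closing metathesis between the enone terminus and the 1,1-disubstituted alkene forms C5=C10 of the 3-methylcyclohexenone, a well-used way to such enones that leaves the silyloxy stereocentre intact.

**Step 7**
Reactants: 9 (5R)-5-[(tert-butyldimethylsilyl)oxy]-3-methylcyclohex-2-en-1-one; 10 methyl pyruvate
Product: 12 methyl (2R)-2-[(1R,6R)-6-[(tert-butyldimethylsilyl)oxy]-4-methyl-2-oxocyclohex-3-en-1-yl]-2-hydroxypropanoate, via lithium dienolate 11 (not isolated)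
Conditions: LiN(iPr)2 (1.05 equiv), THF, −78 °C; then 10 (1.2 equiv), −78 °C; AcOH quench at −78 °C
Reagents that add atoms: lithium diisopropylamide, [Li]N(C(C)C)C(C)C (its lithium is carried only in 11)
Why: Kinetic α′-deprotonation of the enone and lithium aldol addition to the ketone carbonyl of pyruvate. The electrophile should add to C7 anti to the adjacent pseudoaxial silyloxy group (C7/C8 trans), and a closed chair transition state with the cyclic E-enolate, in which the pyruvate ester carbonyl co-ordinates lithium (ester axial, methyl equatorial), should give the 11R carbinol. The cold quench forestalls retro-aldol cleavage.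

**Step 8**
Reactants: 12 methyl (2R)-2-[(1R,6R)-6-[(tert-butyldimethylsilyl)oxy]-4-methyl-2-oxocyclohex-3-en-1-yl]-2-hydroxypropanoate
Product: 14 (3R,3aR,7aR)-3-hydroxy-3,6-dimethyl-3a,7a-dihydro-1-benzofuran-2,4(3H,7H)-dione, via diol ester 13 (not isolated)
Conditions: HF·pyridine, pyridine, THF, 0 °C → rt; then PPTS (cat.), PhH, 50 °C
Reagents that add atoms: none
Why: Fluoride cleavage of the secondary silyl ether, then acid-catalysed lactonisation of the γ-hydroxy ester, helped by the quaternary C11. The ring fusion is trans because C7 and C8 are already trans, and the mildly acidic medium avoids enolisation at C7 and loss of the C8 oxygen.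

**Step 9**
Reactants: 14 (3R,3aR,7aR)-3-hydroxy-3,6-dimethyl-3a,7a-dihydro-1-benzofuran-2,4(3H,7H)-dione
Product: 15 (3R,3aR,7aR)-3,6-dimethyl-3-[(triethylsilyl)oxy]-3a,7a-dihydro-1-benzofuran-2,4(3H,7H)-dione
Conditions: Et3SiOTf, 2,6-lutidine, CH2Cl2, −78 → 0 °C
Reagents that add atoms: triethylsilyl trifluoromethanesulfonate, CC[Si](CC)(CC)OS(=O)(=O)C(F)(F)F
Why: Silyl triflate silylation of a tertiary alcohol; the ether prevents retro-aldol cleavage in the hot tube and places a bulky group on the lower face next to C6.

**Step 10**
Reactants: 15 (3R,3aR,7aR)-3,6-dimethyl-3-[(triethylsilyl)oxy]-3a,7a-dihydro-1-benzofuran-2,4(3H,7H)-dione; 16 1-methylcyclobutene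
Product: 17 (1S,4R,5S,7R,8R,10R,11R) cis-anti-cis tricyclo[4.4.0.0(2,5)]decan-7-one fused to the C11 triethylsilyloxy lactone (bonds C1–C4 and C5–C10 present; cyclobutane on the upper face)
Conditions: hν (366 nm), 16 (10 equiv), CH2Cl2, −40 °C; chromatographic removal of isomers
Reagents that add atoms: none
Why: Triplet enone–alkene [2+2] photocycloaddition. Bonding of C10 to the unsubstituted cyclobutene carbon gives a tertiary cyclobutyl radical that closes on C5, so the head-to-head, cis-fused adduct with the second four-membered ring anti and without adjacent quaternary carbons should form. The upper face is needed: the C11 silyl ether lies under C6, where the C4 methyl of a lower-face adduct would have to sit, but axial bonding at C10 favours the lower face, so the lower-face cis-anti-cis isomer is the expected companion and must be removed, because it would open to the 1(10)E,4Z ring.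

**Step 11 (key step)**
Reactants: 17 (1S,4R,5S,7R,8R,10R,11R) cis-anti-cis tricyclo[4.4.0.0(2,5)]decan-7-one fused to the C11 triethylsilyloxy lactone
Product: 19 (7R,8R,11R)-6-oxo-11-[(triethylsilyl)oxy]germacra-1(10)Z,4E-dien-12,8-olide, via diyl 18 (not isolated)
Conditions: flash vacuum thermolysis, quartz tube, ca. 420 °C, 0.02 mbar, short hot zone; trap at −196 °C
Reagents that add atoms: none
Why: Thermal cycloreversion of a bicyclo[2.2.0]hexane, the known route from enone–cyclobutene photoadducts to cyclodeca-1,5-dienes. Homolysis of the strained C1–C4 bond gives the cyclohexane-1,4-diyl 18, and cleavage of C5–C10, the most substituted bond antiperiplanar to both radical centres, forms C1=C10 and C4=C5 and releases the strain of the second four-membered ring. No ring is closed by a cyclisation: the ten-membered ring arises by loss of the two bonds shared between the three small rings, so neither a closure mode nor high dilution is involved. No stereocentre is created; C1, C4, C5 and C10 are erased and C7, C8 and C11 are not touched. The selectivity needed is which alkene becomes Z: the trans-fused lactone locks the cyclohexanone chair with C11 and O8 equatorial, and on this chair 17 has the C10 methyl and the C5–C4 bond axial and the C10–C1 bond equatorial. The diyl can then only relax to the chair that is cis-fused to this locked chair, with C9 axial, C6 equatorial and the C10 methyl equatorial on the diyl ring. An axial substituent ends cis and an equatorial one trans to the ring CH2 on the new double bond, hence 1(10)Z and 4E. The short contact time, the boat-like Cope transition state that a Z,E-diene requires and the conjugation gained in C4=C5–C6=O should keep 19 from collapsing to the divinylcyclohexanone.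

**Step 12**
Reactants: 19 (7R,8R,11R)-6-oxo-11-[(triethylsilyl)oxy]germacra-1(10)Z,4E-dien-12,8-olide
Product: 20 (6R,7R,8R,11R)-6-hydroxy-11-[(triethylsilyl)oxy]germacra-1(10)Z,4E-dien-12,8-olide
Conditions: NaBH4, CeCl3·7H2O, MeOH, −78 °C
Reagents that add atoms: none
Why: Luche 1,2-reduction of the enone. In the conformer of 19 that keeps C11 pseudo-equatorial and anti to C5, the C4 methyl lies on the C11 side of the ring, and hydride should add to C6 from outside the ring, anti to that methyl and past H7. This gives the 6R carbinol with its hydroxyl close to the plane of C4=C5.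

**Step 13**
Reactants: 20 (6R,7R,8R,11R)-6-hydroxy-11-[(triethylsilyl)oxy]germacra-1(10)Z,4E-dien-12,8-olide
Product: 21 (4S,5S,6S,7R,8R,11R)-4,5-epoxy-6-hydroxy-11-[(triethylsilyl)oxy]germacr-1(10)Z-en-12,8-olide
Conditions: VO(acac)2 (5 mol%), t-BuOOH (anhydrous, in decane), 2,6-lutidine (cat.), CH2Cl2, 0 °C
Reagents that add atoms: tert-butyl hydroperoxide, CC(C)(C)OO
Why: Hydroxyl-directed vanadium-catalysed epoxidation of an allylic alcohol. The vanadate ester on O6 needs a small O–C6–C5=C4 dihedral, which is the arrangement left by step 12, and should deliver oxygen to the outer face of the E alkene (4S,5S). C1=C10 has no directing hydroxyl and should stay untouched; a peracid would be expected to favour the other epoxide through the flipped alkene conformer.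

**Step 14**
Reactants: 22 angelic acid
Product: 23 (Z)-2-methylbut-2-enoic 2,4,6-trichlorobenzoic anhydride
Conditions: 2,4,6-Cl3C6H2COCl (1.0 equiv), Et3N (1.0 equiv), PhMe, rt; filter under argon; kept as a PhMe solution at −20 °C
Reagents that add atoms: 2,4,6-trichlorobenzoyl chloride, O=C(Cl)c1c(Cl)cc(Cl)cc1Cl
Why: Acylation of the triethylammonium carboxylate by the hindered acid chloride, the first stage of a Yamaguchi esterification. No nucleophilic catalyst is present, so the Z alkene should be kept and the anhydride should not disproportionate; one filtered batch supplies steps 15 and 17.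

**Step 15**
Reactants: 21 (4S,5S,6S,7R,8R,11R)-4,5-epoxy-6-hydroxy-11-[(triethylsilyl)oxy]germacr-1(10)Z-en-12,8-olide; 23 (Z)-2-methylbut-2-enoic 2,4,6-trichlorobenzoic anhydride
Product: 24 (4S,5S,6S,7S,8R,11R)-6-angeloyloxy-4,5-epoxy-11-[(triethylsilyl)oxy]germacr-1(10)Z-en-12,8-olide
Conditions: 23 (2 equiv, PhMe solution), Et3N (2 equiv), PhMe, 75 °C
Reagents that add atoms: none
Why: Yamaguchi-type mixed-anhydride esterification run without a nucleophilic catalyst, the usual way to put on an angelate without Z to E isomerisation; the alcohol attacks the less hindered angeloyl carbonyl. The amine takes up the liberated 2,4,6-trichlorobenzoic acid, so the epoxide should be spared.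

**Step 16**
Reactants: 24 (4S,5S,6S,7S,8R,11R)-6-angeloyloxy-4,5-epoxy-11-[(triethylsilyl)oxy]germacr-1(10)Z-en-12,8-olide
Product: 25 (4S,5S,6S,7S,8R,11R)-6-angeloyloxy-4,5-epoxy-11-hydroxygermacr-1(10)Z-en-12,8-olide
Conditions: HF·pyridine, excess pyridine, THF, 0 °C → rt
Reagents that add atoms: none
Why: Fluoride cleavage of the silyl ether of an α-hydroxy lactone; the pyridine buffer should spare the epoxide and the angelate.

**Step 17**
Reactants: 25 (4S,5S,6S,7S,8R,11R)-6-angeloyloxy-4,5-epoxy-11-hydroxygermacr-1(10)Z-en-12,8-olide; 23 (Z)-2-methylbut-2-enoic 2,4,6-trichlorobenzoic anhydride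
Product: 27 (4S,5S,6S,7S,8R,11R)-6,11-bis(angeloyloxy)-4,5-epoxygermacr-1(10)Z-en-12,8-olide (the target), via lithium alkoxide 26 (not isolated)
Conditions: 25, LiN(SiMe3)2 (1.05 equiv), THF, −78 °C; then 23 (1.5 equiv, PhMe solution), −78 → −20 °C
Reagents that add atoms: lithium bis(trimethylsilyl)amide, [Li]N([Si](C)(C)C)[Si](C)(C)C (its lithium only in 26)
Why: O-Acylation of a lithium alkoxide by a mixed anhydride at its less hindered carbonyl. One equivalent of base should deprotonate only the acidic tertiary α-hydroxy lactone hydroxyl, and the low temperature and the absence of a nucleophilic catalyst should keep both angelates Z.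

## Compound list

1 | ethyl (3S)-4-chloro-3-hydroxybutanoate | CCOC(=O)C[C@@H](CCl)O | starting material
2 | ethyl 2-[(2S)-oxiran-2-yl]acetate | CCOC(=O)C[C@H]1CO1 | intermediate
3 | isopropenylmagnesium bromide (prop-1-en-2-ylmagnesium bromide) | CC(=C)[Mg]Br | starting material
4 | ethyl (3R)-3-hydroxy-5-methylhex-5-enoate | CCOC(=O)C[C@@H](CC(C)=C)O | intermediate
5 | ethyl (3R)-3-[(tert-butyldimethylsilyl)oxy]-5-methylhex-5-enoate | CCOC(=O)C[C@@H](CC(C)=C)O[Si](C)(C)C(C)(C)C | intermediate
6 | (3R)-3-[(tert-butyldimethylsilyl)oxy]-N-methoxy-N,5-dimethylhex-5-enamide | CON(C)C(=O)C[C@@H](CC(C)=C)O[Si](C)(C)C(C)(C)C | intermediate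
7 | vinylmagnesium bromide | C=C[Mg]Br | starting material
8 | (5R)-5-[(tert-butyldimethylsilyl)oxy]-7-methylocta-1,7-dien-3-one | C=CC(=O)C[C@@H](CC(C)=C)O[Si](C)(C)C(C)(C)C | intermediate
9 | (5R)-5-[(tert-butyldimethylsilyl)oxy]-3-methylcyclohex-2-en-1-one | O=C1C[C@@H](CC(C)=C1)O[Si](C)(C)C(C)(C)C | intermediate
10 | methyl pyruvate | CC(=O)C(=O)OC | starting material
11 | lithium (3R)-3-[(tert-butyldimethylsilyl)oxy]-5-methylcyclohexa-1,5-dien-1-olate (α′-dienolate of 9) | [Li]OC1=C[C@H](O[Si](C)(C)C(C)(C)C)CC(C)=C1 | intermediate
12 | methyl (2R)-2-[(1R,6R)-6-[(tert-butyldimethylsilyl)oxy]-4-methyl-2-oxocyclohex-3-en-1-yl]-2-hydroxypropanoate | O=C1[C@@H]([C@@](C)(O)C(=O)OC)[C@@H](CC(C)=C1)O[Si](C)(C)C(C)(C)C | intermediate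
13 | methyl (2R)-2-hydroxy-2-[(1R,6R)-6-hydroxy-4-methyl-2-oxocyclohex-3-en-1-yl]propanoate | O=C1[C@@H]([C@@](C)(O)C(=O)OC)[C@@H](CC(C)=C1)O | intermediate
14 | (3R,3aR,7aR)-3-hydroxy-3,6-dimethyl-3a,7a-dihydro-1-benzofuran-2,4(3H,7H)-dione (trans-fused) | O=C1[C@@H]2[C@@H](CC(C)=C1)OC(=O)[C@]2(C)O | intermediate
15 | (3R,3aR,7aR)-3,6-dimethyl-3-[(triethylsilyl)oxy]-3a,7a-dihydro-1-benzofuran-2,4(3H,7H)-dione | O=C1[C@@H]2[C@@H](CC(C)=C1)OC(=O)[C@]2(C)O[Si](CC)(CC)CC | intermediate
16 | 1-methylcyclobutene | CC1=CCC1 | starting material
17 | (1S,4R,5S,7R,8R,10R,11R) cis-anti-cis tricyclo[4.4.0.0(2,5)]decan-7-one fused to the C11 triethylsilyloxy lactone (germacrane locants; extra bonds C1–C4 and C5–C10; cyclobutane on the face of H7 and O8) | O=C1[C@@H]2[C@@H](C[C@]3(C)[C@H]4CC[C@@]4(C)[C@H]13)OC(=O)[C@]2(C)O[Si](CC)(CC)CC | intermediate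
18 | cyclohexane-1,4-diyl from 17 (radical centres C1 and C4; bond C5–C10 still present) | O=C1[C@@H]2[C@@H](C[C@]3(C)[CH]CC[C](C)[C@H]13)OC(=O)[C@]2(C)O[Si](CC)(CC)CC | intermediate
19 | (7R,8R,11R)-6-oxo-11-[(triethylsilyl)oxy]germacra-1(10)Z,4E-dien-12,8-olide | O=C1[C@@H]2[C@@H](C/C(C)=C\CC/C(C)=C/1)OC(=O)[C@]2(C)O[Si](CC)(CC)CC | intermediate
20 | (6R,7R,8R,11R)-6-hydroxy-11-[(triethylsilyl)oxy]germacra-1(10)Z,4E-dien-12,8-olide | O[C@H]1[C@@H]2[C@@H](C/C(C)=C\CC/C(C)=C/1)OC(=O)[C@]2(C)O[Si](CC)(CC)CC | intermediate
21 | (4S,5S,6S,7R,8R,11R)-4,5-epoxy-6-hydroxy-11-[(triethylsilyl)oxy]germacr-1(10)Z-en-12,8-olide | O[C@H]1[C@@H]2[C@@H](C/C(C)=C\CC[C@]3(C)O[C@@H]13)OC(=O)[C@]2(C)O[Si](CC)(CC)CC | intermediate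
22 | angelic acid, (Z)-2-methylbut-2-enoic acid | C/C=C(/C)C(=O)O | starting material
23 | (Z)-2-methylbut-2-enoic 2,4,6-trichlorobenzoic anhydride | C/C=C(/C)C(=O)OC(=O)c1c(Cl)cc(Cl)cc1Cl | intermediate
24 | (4S,5S,6S,7S,8R,11R)-6-angeloyloxy-4,5-epoxy-11-[(triethylsilyl)oxy]germacr-1(10)Z-en-12,8-olide | C/C=C(/C)C(=O)O[C@H]1[C@@H]2[C@@H](C/C(C)=C\CC[C@]3(C)O[C@@H]13)OC(=O)[C@]2(C)O[Si](CC)(CC)CC | intermediate
25 | (4S,5S,6S,7S,8R,11R)-6-angeloyloxy-4,5-epoxy-11-hydroxygermacr-1(10)Z-en-12,8-olide | C/C=C(/C)C(=O)O[C@H]1[C@@H]2[C@@H](C/C(C)=C\CC[C@]3(C)O[C@@H]13)OC(=O)[C@]2(C)O | intermediate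
26 | lithium C11 alkoxide of 25 | C/C=C(/C)C(=O)O[C@H]1[C@@H]2[C@@H](C/C(C)=C\CC[C@]3(C)O[C@@H]13)OC(=O)[C@]2(C)O[Li] | intermediate
27 | (4S,5S,6S,7S,8R,11R)-6,11-bis(angeloyloxy)-4,5-epoxygermacr-1(10)Z-en-12,8-olide | C/C=C(/C)C(=O)O[C@H]1[C@@H]2[C@@H](C/C(C)=C\CC[C@]3(C)O[C@@H]13)OC(=O)[C@]2(C)OC(=O)/C(C)=C\C | target

## Step count and least certain steps

Total: 17 steps. Longest linear sequence: 16 steps (1 → 27 through steps 1–13 and 15–17); step 14 is a one-step branch from 22 that supplies 23 to steps 15 and 17. Compounds 3, 7, 10, 16 and 22 enter as purchased reagents.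

**Step 11 (key step).**
- Most likely failure: the reaction does not stop at 19. The dienone can go on by Cope rearrangement in or behind the hot zone. On the hot wall it can also enolise at C7, which opens the way to loss of the lactone carboxylate from C8 and removes the chair lock that dictates the alkene geometry.
- Fallback: take the ketone out before the ring is opened. It sets out from 17. NaBH4 reduction gives the tricyclic C6 carbinol F1 (either C6 epimer serves). Flash thermolysis of F1, in which C7 can no longer enolise and the lactone lock is unchanged, should give the cyclodecadienol F2. Oxidation of this allylic alcohol with Dess–Martin periodinane comes back to the route at 19. The price is that conjugation no longer disfavours the Cope step, so the contact time has to stay short.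

**Step 10.**
- Most likely failure: addition to the wrong face. Bonding at C10 is stereoelectronically easier in the axial direction, which is the lower face of the lactone-locked enone, and the silyl ether may not outweigh this. The lower-face adduct leads to the wrong alkene geometries. Head-to-tail and trans-fused adducts are smaller risks.
- Fallback: replace substrate control by catalyst control. From 15, irradiation at 366 nm in CH2Cl2 at −75 °C with 16 is run in the presence of an AlBr3-activated chiral oxazaborolidine Lewis acid bound to the C6 carbonyl, in the enantiomer that covers the lower face. This is the known way to face-selective intermolecular enone–alkene photocycloadditions of 3-methylcyclohexenones, and it comes back at 17 without a new compound.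

**Step 7.**
- Most likely failure: poor control of C11, if the pyruvate does not react through the chelated chair. Loss of the silyloxide from the dienolate, proton transfer from pyruvate to the enolate and retro-aldol cleavage on warming are further risks.
- Fallback: a catalyst-controlled Mukaiyama addition. From 9, LiN(iPr)2 with Me3SiCl present from the start gives the trimethylsilyl dienol ether F3. This is added to 10 with Cu(OTf)2 and a tert-butyl-bis(oxazoline) ligand (10 mol%) in THF at −78 °C, in the ligand enantiomer that exposes the pyruvate face leading to 11R. The C7 face stays under control of the C8 silyloxy group, and acidic work-up comes back at 12.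

**Step 12.**
- Most likely failure: hydride addition through the conformer with the flipped enone unit. This would give the 6-epimer and, after step 13, the wrong epoxide as well.
- Fallback: stereoinversion instead of face-selective reduction. From 19 the 6S alcohol F4 is accepted. Mitsunobu reaction (PPh3, DIAD, 4-nitrobenzoic acid) gives the inverted 6R 4-nitrobenzoate F5, and K2CO3 in MeOH at 0 °C comes back at 20.

**Step 17.**
- Most likely failure: incomplete acylation of the hindered tertiary alkoxide, isomerisation of an angelate to the tiglate, or acyl transfer from O6 to O11 followed by reaction of the freed C6 alkoxide with the epoxide.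
- Fallback: build the Z double bond on the ester. From 25, Steglich esterification (DCC, DMAP) with 2-[bis(2,2,2-trifluoroethoxy)phosphoryl]propanoic acid gives the phosphonate ester F6; the acid being activated carries no alkene, and the C6 ester already in place is not an acyl donor under these conditions. Still–Gennari olefination (KN(SiMe3)2, 18-crown-6, acetaldehyde, THF, −78 °C) comes back at 27.

## Further compounds

F1 | step 11 | tricyclic C6 carbinol from 17 (C6 unspecified) | OC1[C@@H]2[C@@H](C[C@]3(C)[C@H]4CC[C@@]4(C)[C@H]13)OC(=O)[C@]2(C)O[Si](CC)(CC)CC
F2 | step 11 | (7R,8R,11R)-6-hydroxy-11-[(triethylsilyl)oxy]germacra-1(10)Z,4E-dien-12,8-olide, C6 unspecified | OC1[C@@H]2[C@@H](C/C(C)=C\CC/C(C)=C/1)OC(=O)[C@]2(C)O[Si](CC)(CC)CC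
F0 | step 10 | none | none
F3 | step 7 | (R)-tert-butyldimethyl{[5-methyl-3-(trimethylsilyloxy)cyclohexa-2,4-dien-1-yl]oxy}silane | C[Si](C)(C)OC1=C[C@H](O[Si](C)(C)C(C)(C)C)CC(C)=C1
F4 | step 12 | (6S,7R,8R,11R)-6-hydroxy-11-[(triethylsilyl)oxy]germacra-1(10)Z,4E-dien-12,8-olide (6-epimer of 20) | O[C@@H]1[C@@H]2[C@@H](C/C(C)=C\CC/C(C)=C/1)OC(=O)[C@]2(C)O[Si](CC)(CC)CC
F5 | step 12 | 4-nitrobenzoate of 20 (6R) | O=C(O[C@H]1[C@@H]2[C@@H](C/C(C)=C\CC/C(C)=C/1)OC(=O)[C@]2(C)O[Si](CC)(CC)CC)c1ccc(cc1)[N+](=O)[O-]
F6 | step 17 | C11 2-[bis(2,2,2-trifluoroethoxy)phosphoryl]propanoate of 25 | C/C=C(/C)C(=O)O[C@H]1[C@@H]2[C@@H](C/C(C)=C\CC[C@]3(C)O[C@@H]13)OC(=O)[C@]2(C)OC(=O)C(C)P(=O)(OCC(F)(F)F)OCC(F)(F)F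
A1 | alternative 1 | acyclic β-keto thioester on the citramalate core (C7 epimerising) | COC(=O)[C@](C)(O)C(C(=O)SCC)C(=O)C/C(C)=C\I
A2 | alternative 1 | trans,trans-lactone with free C11 hydroxyl, C6 thioester and Z vinyl iodide | CCSC(=O)[C@@H]1[C@@H](C/C(C)=C\I)OC(=O)[C@]1(C)O
A3 | alternative 2 | open-chain C5 aldehyde / C4 methyl ketone with the lactone in place | COc1ccc(CO[C@H](C=O)[C@@H]2[C@@H](C/C(C)=C\CCC(C)=O)OC(=O)[C@]2(C)O[Si](CC)(CC)CC)cc1
A4 | alternative 2 | ten-membered cis C4,C5-diol, C5 epimeric to the target | COc1ccc(CO[C@H]2[C@@H]3[C@@H](C/C(C)=C\CC[C@](C)(O)[C@@H]2O)OC(=O)[C@]3(C)O[Si](CC)(CC)CC)cc1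
A5 | alternative 3 | open-chain E diene with terminal vinyl group and Z vinyl iodide | CC[Si](CC)(CC)O[C@H](/C=C(C)/C=C)[C@@H]1[C@@H](C/C(C)=C\I)OC(=O)[C@]1(C)O[Si](CC)(CC)CC
A6 | alternative 3 | (1(10)Z,4E)-germacradienolide, C6 and C11 triethylsilyl ethers | CC[Si](CC)(CC)O[C@H]1[C@@H]2[C@@H](C/C(C)=C\CC/C(C)=C/1)OC(=O)[C@]2(C)O[Si](CC)(CC)CC
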